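**Plan** (isochromene numbering: C1, O2, C3, C4, C4a, C5, C6, C7, C8, C8a; ring A = carbocycle, ring B = pyran; the same labels are used for the corresponding atoms of acyclic intermediates)
- Cuts: after the protecting groups, both rings are opened at once through the fusion bond C4a–C8a and the bond O2–C1; the open chain is then cut at the C7–O ester bond, at C5–C6 (alkyne to carbonyl) and at C7–C8 (acyl group to the lactate carbon).
- Enabling feature: O2–C1 and C4a–C8a are the two σ bonds that a 1-oxadiene O2=C3–C4=C4a forms with an enol ether C1=C8a, and the C4a=C5 bond of ring A is what the second π bond of an allene C4=C4a=C5 leaves behind, so an allenyl ketone tethered to an alkoxy enone holds rings A and B in latent form.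
- Forward order: the alkyne arm (C3–C5) and the aroyl acid are made separately; the chain is joined around C7 in the order C7–C8 (enolate acylation), C5–C6 (acetylide on the lactone), C7–O (aroylation); oxidation gives the diketo ynone, one base-triggered cascade closes ring A and ring B together, and a single acid treatment deprotects.
- Stereochemistry: C7, the only stereocentre, comes from (S)-lactic acid by self-regeneration of stereocentres through its cis pivalaldehyde acetal; it is quaternary and non-enolisable from step 7 on.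

Key step: step 13

Remark 1: the enol ether is carried as the ethyl ether because (E)-3-ethoxyacryloyl chloride is a catalogue reagent, so ethanol and not methanol leaves in step 13.
Remark 2: C6 is kept at the carbinol level from step 8 to step 12, because a tertiary alcohol next to an alkynyl ketone would be prone to close to a 3(2H)-furanone under the basic aroylation conditions.
Remark 3: the carbinol centres at C3 and C6 are carried as epimer mixtures (both become ketones in step 12), and the diketo ynone 25 is (R) by the sequence rules although C7 keeps the spatial arrangement of the (S)-configured target.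

**Route**

Step 1
Reactants: 1 2,2-dimethoxyacetaldehyde; 2 tert-butyl (triphenylphosphoranylidene)acetate
Product: 3 tert-butyl (2E)-4,4-dimethoxybut-2-enoate
Conditions: 1 (60% in H2O), CH2Cl2, 0 °C → rt
Reagents that add atoms: none
Why: Wittig olefination with a stabilised ylide, which should be (E)-selective and tolerates the aqueous aldehyde solution.

Step 2
Reactants: 3 tert-butyl (2E)-4,4-dimethoxybut-2-enoate
Product: 4 tert-butyl (2E)-4-oxobut-2-enoate
Conditions: Amberlyst-15 (H+ form), acetone/H2O (10:1), rt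
Reagents that add atoms: water, O
Why: Acid-catalysed acetal hydrolysis on a sulfonic acid resin, mild enough to leave the tert-butyl ester intact.

Step 3
Reactants: 4 tert-butyl (2E)-4-oxobut-2-enoate; 5 propargyl bromide
Product: 7 racemic tert-butyl (2E)-4-hydroxyhept-2-en-6-ynoate, via allenylzinc bromide 6 (not isolated)
Conditions: Zn dust, THF/sat. aq. NH4Cl, 0 °C
Reagents that add atoms: none
Why: Barbier propargylation, in which the allenylzinc bromide adds 1,2 to the aldehyde through an SE2' transition state to give the homopropargylic alcohol, while the enoate, the weaker acceptor, is left alone.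

Step 4
Reactants: 7 racemic tert-butyl (2E)-4-hydroxyhept-2-en-6-ynoate
Product: 8 racemic tert-butyl (2E)-4-[(triethylsilyl)oxy]hept-2-en-6-ynoate
Conditions: Et3SiCl, imidazole, CH2Cl2, 0 °C
Reagents that add atoms: triethylsilyl chloride, CC[Si](Cl)(CC)CC
Why: Standard silylation of a secondary alcohol (silyl chloride, imidazole); the triethylsilyl ether keeps the future C3 ketone masked through the organolithium steps and is removed together with the C6 silyl ether in step 11.

Step 5
Reactants: 9 orsellinic acid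
Product: 11 2,4-bis(methoxymethoxy)-6-methylbenzoic acid, via methoxymethyl ester 10 (not isolated)
Conditions: NaH, MeOCH2Cl, DMF, 0 °C → rt; then aq. NaOH, MeOH, 60 °C; aq. HCl to pH 4, 0 °C
Reagents that add atoms: chloromethyl methyl ether, COCCl; sodium hydroxide, [Na+].[OH-]
Why: Williamson-type alkylation of the carboxylate and of both phenoxides followed by saponification of the labile methoxymethyl ester, the aryl methoxymethyl ethers being stable to hydroxide and to brief acidification at pH 4.

Step 6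
Reactants: 12 (S)-lactic acid
Product: 13 (2S,5S)-2-tert-butyl-5-methyl-1,3-dioxolan-4-one
Conditions: t-BuCHO, TsOH·H2O (cat.), H2SO4 (cat.), pentane, reflux (Dean–Stark); crystallisation from Et2O/pentane, −78 °C
Reagents that add atoms: pivalaldehyde, CC(C)(C)C=O
Why: Acid-catalysed acetalisation of the α-hydroxy acid with azeotropic removal of water should favour the cis acetal, which is purified by low-temperature crystallisation, so that the lactate centre is relayed to the acetal carbon before it is flattened in step 7.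

Step 7
Reactants: 13 (2S,5S)-2-tert-butyl-5-methyl-1,3-dioxolan-4-one; 14 (2E)-3-ethoxyprop-2-enoyl chloride
Product: 16 (2S,5R)-2-tert-butyl-5-[(2E)-3-ethoxyprop-2-enoyl]-5-methyl-1,3-dioxolan-4-one, via lithium enolate 15 (not isolated)
Conditions: LiN(i-Pr)2, THF, −78 °C; then cannulated into 14, THF, −78 °C
Reagents that add atoms: none
Why: Claisen-type C-acylation of a lithium ester enolate by an acid chloride, in which the electrophile approaches the planar enolate anti to the tert-butyl group and so sets the quaternary centre (later C7) with net retention of the lactate configuration, the product having no α-hydrogen left for proton transfer.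

Step 8
Reactants: 8 racemic tert-butyl (2E)-4-[(triethylsilyl)oxy]hept-2-en-6-ynoate; 16 (2S,5R)-2-tert-butyl-5-[(2E)-3-ethoxyprop-2-enoyl]-5-methyl-1,3-dioxolan-4-one
Product: 19 tert-butyl (2E,9S,11E)-12-ethoxy-8,9-dihydroxy-9-methyl-10-oxo-4-[(triethylsilyl)oxy]dodeca-2,11-dien-6-ynoate (epimers at C4 and C8 of the chain), via lithium acetylide 17 (not isolated), via hydroxy ynone 18 (not isolated)
Conditions: 8, LiN(SiMe3)2, THF, −78 °C; then 16, −78 °C; AcOH, −78 → 0 °C, extraction; crude 18, NaBH4, CeCl3·7H2O, MeOH, −78 °C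
Reagents that add atoms: none
Why: Addition of a lithium acetylide to an activated lactone (the 1,3-dioxolan-4-one carbonyl is far more electrophilic than the vinylogous-ester carbonyl), collapse of the hemiketal on protonation with loss of pivalaldehyde, then Luche 1,2-reduction of the ynone as the most electrophilic carbonyl present, so that the α'-hydroxy ynone is removed before it can cyclise and the new C6 carbinol, reoxidised in step 12, needs no stereocontrol.

Step 9
Reactants: 19 tert-butyl (2E,9S,11E)-12-ethoxy-8,9-dihydroxy-9-methyl-10-oxo-4-[(triethylsilyl)oxy]dodeca-2,11-dien-6-ynoate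
Product: 20 tert-butyl (2E,9S,11E)-12-ethoxy-9-hydroxy-9-methyl-10-oxo-4,8-bis[(triethylsilyl)oxy]dodeca-2,11-dien-6-ynoate
Conditions: Et3SiCl, imidazole, DMF, 0 °C
Reagents that add atoms: triethylsilyl chloride, CC[Si](Cl)(CC)CC
Why: Chemoselective silylation, since the silyl chloride/imidazole pair should react with the secondary propargylic alcohol only and leave the hindered tertiary α-ketol as the single free hydroxyl for step 10.

Step 10
Reactants: 11 2,4-bis(methoxymethoxy)-6-methylbenzoic acid; 20 tert-butyl (2E,9S,11E)-12-ethoxy-9-hydroxy-9-methyl-10-oxo-4,8-bis[(triethylsilyl)oxy]dodeca-2,11-dien-6-ynoate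
Product: 23 tert-butyl (2E,9S,11E)-9-{[2,4-bis(methoxymethoxy)-6-methylbenzoyl]oxy}-12-ethoxy-9-methyl-10-oxo-4,8-bis[(triethylsilyl)oxy]dodeca-2,11-dien-6-ynoate, via acyl fluoride 21 (not isolated), via lithium alkoxide 22 (not isolated)
Conditions: 11, cyanuric fluoride, pyridine, CH2Cl2, −10 °C → rt (crude 21); 20, LiN(SiMe3)2, THF, −78 °C; then 21, −78 → −20 °C
Reagents that add atoms: none
Why: O-Acylation of a lithium tertiary alkoxide by an acyl fluoride, where the small leaving group and the strong Li–F bond offset the two ortho substituents of the acyl donor, the low temperature holds back silyl migration, and no alkynyl ketone is present for the alkoxide to attack.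

Step 11
Reactants: 23 tert-butyl (2E,9S,11E)-9-{[2,4-bis(methoxymethoxy)-6-methylbenzoyl]oxy}-12-ethoxy-9-methyl-10-oxo-4,8-bis[(triethylsilyl)oxy]dodeca-2,11-dien-6-ynoate
Product: 24 tert-butyl (2E,9S,11E)-9-{[2,4-bis(methoxymethoxy)-6-methylbenzoyl]oxy}-12-ethoxy-4,8-dihydroxy-9-methyl-10-oxododeca-2,11-dien-6-ynoate
Conditions: HF·pyridine, pyridine, THF, 0 °C
Reagents that add atoms: none
Why: Fluoride-driven cleavage of both triethylsilyl ethers under buffered, weakly acidic conditions, which should avoid acyl migration and retro-aldol cleavage and spare the aryl acetals, the enol ether and the tert-butyl ester; the diol is oxidised at once because a free C6 hydroxyl can add to the ethoxy enone.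

Step 12
Reactants: 24 tert-butyl (2E,9S,11E)-9-{[2,4-bis(methoxymethoxy)-6-methylbenzoyl]oxy}-12-ethoxy-4,8-dihydroxy-9-methyl-10-oxododeca-2,11-dien-6-ynoate
Product: 25 tert-butyl (2E,9R,11E)-9-{[2,4-bis(methoxymethoxy)-6-methylbenzoyl]oxy}-12-ethoxy-9-methyl-4,8,10-trioxododeca-2,11-dien-6-ynoate
Conditions: Dess–Martin periodinane, NaHCO3, CH2Cl2, 0 °C; filtered through Florisil and used at once
Reagents that add atoms: none
Why: Dess–Martin oxidation of the propargylic and the allylic carbinol to the ynone and the ene-dione under bicarbonate buffering, with no epimerisable centre since C7 bears no hydrogen; the C4 methylene of 25 is highly acidic, so the crude product goes straight into step 13.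

Step 13
Reactants: 25 tert-butyl (2E,9R,11E)-9-{[2,4-bis(methoxymethoxy)-6-methylbenzoyl]oxy}-12-ethoxy-9-methyl-4,8,10-trioxododeca-2,11-dien-6-ynoate
Product: 28 tert-butyl (2E)-3-[(7S)-7-{[2,4-bis(methoxymethoxy)-6-methylbenzoyl]oxy}-7-methyl-6,8-dioxo-7,8-dihydro-6H-isochromen-3-yl]prop-2-enoate, via diacylallene 26 (not isolated), via ethoxy acetal 27 (not isolated)
Conditions: Et3N (1 equiv), toluene, 0 → 40 °C
Reagents that add atoms: none
Why: Proposed new method: triethylamine should remove a C4 proton (activated by the C3 ketone and by the ynone) and reprotonation at C5 gives the 1,3-diacylallene 26, whose 1-oxadiene O2=C3–C4=C4a adds across the push–pull enol ether C1=C8a in an inverse-electron-demand hetero-Diels–Alder reaction (C8a to the central allene carbon C4a, the C3 oxygen to C1), after which E1cB loss of ethanol from acetal 27, whose C8a hydrogen is α to C8=O and vinylogous to C6=O, leaves the C1=C8a enol ether. The closest known reaction types are the base-mediated isomerisation of propargyl ketones to allenyl ketones and intramolecular hetero-Diels–Alder reactions of enones with enol ethers. Ring A closes through C4a–C8a as a six-membered carbocycle by 6-exo attack of C8a on the digonal allene carbon across the C6–C7–C8 tether, the C4a=C5 π bond staying in the ring, and ring B closes through O2–C1 as the pyran of the [4+2] adduct (6-exo-trig capture of the oxocarbenium carbon C1 if the process is stepwise). No stereocentre is created: C7 is quaternary and untouched, the centres at C1 and C8a of 27 are erased by the elimination, and the allene axis is consumed. The step needs carbon–carbon bond formation at C4a to outrun oxygen attack on the allene and intermolecular Michael addition; the polarity match (nucleophilic C8a, doubly acceptor-activated C4a), the C5 substituents lying in the plane of the C4=C4a π lobes and the short tether should secure the 6,6-fused product.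

Step 14
Reactants: 28 tert-butyl (2E)-3-[(7S)-7-{[2,4-bis(methoxymethoxy)-6-methylbenzoyl]oxy}-7-methyl-6,8-dioxo-7,8-dihydro-6H-isochromen-3-yl]prop-2-enoate
Product: 29 (S)-mitorubrinic acid
Conditions: CF3CO2H/CH2Cl2 (1:3), H2O (5 equiv), 0 °C → rt
Reagents that add atoms: none
Why: Acidolysis, in which CF3CO2H should cleave both aryl methoxymethyl acetals (hydrolysed by the added water) and the tert-butyl ester (loss of 2-methylpropene), while the tertiary aroyl ester, whose ionisation is disfavoured by the two flanking carbonyls, and the acid-stable azaphilone chromophore remain.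

**Compound list**

1 | 2,2-dimethoxyacetaldehyde | COC(OC)C=O | starting material
2 | tert-butyl (triphenylphosphoranylidene)acetate | CC(C)(C)OC(=O)C=P(c1ccccc1)(c1ccccc1)c1ccccc1 | starting material
3 | tert-butyl (2E)-4,4-dimethoxybut-2-enoate | COC(OC)/C=C/C(=O)OC(C)(C)C | intermediate
4 | tert-butyl (2E)-4-oxobut-2-enoate | O=C/C=C/C(=O)OC(C)(C)C | intermediate
5 | propargyl bromide (3-bromoprop-1-yne) | C#CCBr | starting material
6 | allenylzinc bromide (propa-1,2-dienylzinc bromide, formed in situ) | C=C=C[Zn]Br | intermediate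
7 | racemic tert-butyl (2E)-4-hydroxyhept-2-en-6-ynoate | C#CCC(O)/C=C/C(=O)OC(C)(C)C | intermediate
8 | racemic tert-butyl (2E)-4-[(triethylsilyl)oxy]hept-2-en-6-ynoate | C#CCC(O[Si](CC)(CC)CC)/C=C/C(=O)OC(C)(C)C | intermediate
9 | orsellinic acid (2,4-dihydroxy-6-methylbenzoic acid) | Cc1cc(O)cc(O)c1C(=O)O | starting material
10 | methoxymethyl 2,4-bis(methoxymethoxy)-6-methylbenzoate (formed in situ) | Cc1cc(OCOC)cc(OCOC)c1C(=O)OCOC | intermediate
11 | 2,4-bis(methoxymethoxy)-6-methylbenzoic acid | Cc1cc(OCOC)cc(OCOC)c1C(=O)O | intermediate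
12 | (S)-lactic acid | C[C@H](O)C(=O)O | starting material
13 | (2S,5S)-2-tert-butyl-5-methyl-1,3-dioxolan-4-one (cis) | C[C@@H]1O[C@H](C(C)(C)C)OC1=O | intermediate
14 | (2E)-3-ethoxyprop-2-enoyl chloride | CCO/C=C/C(Cl)=O | starting material
15 | lithium (2S)-2-tert-butyl-5-methyl-1,3-dioxol-4-olate (enolate of 13, formed in situ) | [Li+].CC1=C([O-])O[C@@H](C(C)(C)C)O1 | intermediate
16 | (2S,5R)-2-tert-butyl-5-[(2E)-3-ethoxyprop-2-enoyl]-5-methyl-1,3-dioxolan-4-one | C[C@]1(C(=O)/C=C/OCC)O[C@H](C(C)(C)C)OC1=O | intermediate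
17 | lithium acetylide of 8 (formed in situ) | [Li+].[C-]#CCC(O[Si](CC)(CC)CC)/C=C/C(=O)OC(C)(C)C | intermediate
18 | tert-butyl (2E,9R,11E)-12-ethoxy-9-hydroxy-9-methyl-8,10-dioxo-4-[(triethylsilyl)oxy]dodeca-2,11-dien-6-ynoate (C4 epimers, not purified) | CCO/C=C/C(=O)[C@@](C)(O)C(=O)C#CCC(O[Si](CC)(CC)CC)/C=C/C(=O)OC(C)(C)C | intermediate
19 | tert-butyl (2E,9S,11E)-12-ethoxy-8,9-dihydroxy-9-methyl-10-oxo-4-[(triethylsilyl)oxy]dodeca-2,11-dien-6-ynoate (C4 and C8 epimers) | CCO/C=C/C(=O)[C@@](C)(O)C(O)C#CCC(O[Si](CC)(CC)CC)/C=C/C(=O)OC(C)(C)C | intermediate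
20 | tert-butyl (2E,9S,11E)-12-ethoxy-9-hydroxy-9-methyl-10-oxo-4,8-bis[(triethylsilyl)oxy]dodeca-2,11-dien-6-ynoate (C4 and C8 epimers) | CCO/C=C/C(=O)[C@@](C)(O)C(O[Si](CC)(CC)CC)C#CCC(O[Si](CC)(CC)CC)/C=C/C(=O)OC(C)(C)C | intermediate
21 | 2,4-bis(methoxymethoxy)-6-methylbenzoyl fluoride (used crude) | Cc1cc(OCOC)cc(OCOC)c1C(F)=O | intermediate
22 | lithium alkoxide of 20 (formed in situ) | [Li+].CCO/C=C/C(=O)[C@@](C)([O-])C(O[Si](CC)(CC)CC)C#CCC(O[Si](CC)(CC)CC)/C=C/C(=O)OC(C)(C)C | intermediate
23 | tert-butyl (2E,9S,11E)-9-{[2,4-bis(methoxymethoxy)-6-methylbenzoyl]oxy}-12-ethoxy-9-methyl-10-oxo-4,8-bis[(triethylsilyl)oxy]dodeca-2,11-dien-6-ynoate (C4 and C8 epimers) | Cc1cc(OCOC)cc(OCOC)c1C(=O)O[C@@](C(=O)/C=C/OCC)(C)C(O[Si](CC)(CC)CC)C#CCC(O[Si](CC)(CC)CC)/C=C/C(=O)OC(C)(C)C | intermediate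
24 | tert-butyl (2E,9S,11E)-9-{[2,4-bis(methoxymethoxy)-6-methylbenzoyl]oxy}-12-ethoxy-4,8-dihydroxy-9-methyl-10-oxododeca-2,11-dien-6-ynoate (C4 and C8 epimers) | Cc1cc(OCOC)cc(OCOC)c1C(=O)O[C@@](C(=O)/C=C/OCC)(C)C(O)C#CCC(O)/C=C/C(=O)OC(C)(C)C | intermediate
25 | tert-butyl (2E,9R,11E)-9-{[2,4-bis(methoxymethoxy)-6-methylbenzoyl]oxy}-12-ethoxy-9-methyl-4,8,10-trioxododeca-2,11-dien-6-ynoate (precursor of the key step) | Cc1cc(OCOC)cc(OCOC)c1C(=O)O[C@@](C(=O)/C=C/OCC)(C)C(=O)C#CCC(=O)/C=C/C(=O)OC(C)(C)C | intermediate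
26 | tert-butyl (2E,9S,11E)-9-{[2,4-bis(methoxymethoxy)-6-methylbenzoyl]oxy}-12-ethoxy-9-methyl-4,8,10-trioxododeca-2,5,6,11-tetraenoate (1,3-diacylallene, formed in situ) | Cc1cc(OCOC)cc(OCOC)c1C(=O)O[C@@](C(=O)/C=C/OCC)(C)C(=O)C=C=CC(=O)/C=C/C(=O)OC(C)(C)C | intermediate
27 | tert-butyl (2E)-3-[(7S)-7-{[2,4-bis(methoxymethoxy)-6-methylbenzoyl]oxy}-1-ethoxy-7-methyl-6,8-dioxo-1,7,8,8a-tetrahydro-6H-isochromen-3-yl]prop-2-enoate (C1 and C8a epimers, formed in situ) | Cc1cc(OCOC)cc(OCOC)c1C(=O)O[C@@]1(C)C(=O)C=C2C=C(/C=C/C(=O)OC(C)(C)C)OC(OCC)C2C1=O | intermediate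
28 | tert-butyl (2E)-3-[(7S)-7-{[2,4-bis(methoxymethoxy)-6-methylbenzoyl]oxy}-7-methyl-6,8-dioxo-7,8-dihydro-6H-isochromen-3-yl]prop-2-enoate (product of the key step) | Cc1cc(OCOC)cc(OCOC)c1C(=O)O[C@@]1(C)C(=O)C=C2C=C(/C=C/C(=O)OC(C)(C)C)OC=C2C1=O | intermediate
29 | (S)-mitorubrinic acid, (2E)-3-[(7S)-7-[(2,4-dihydroxy-6-methylbenzoyl)oxy]-7-methyl-6,8-dioxo-7,8-dihydro-6H-isochromen-3-yl]prop-2-enoic acid | Cc1cc(O)cc(O)c1C(=O)O[C@@]1(C)C(=O)C=C2C=C(/C=C/C(=O)O)OC=C2C1=O | target

**Count and risks**

Total step count: 14.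
Longest linear sequence: 11 steps (steps 1, 2, 3, 4, 8, 9, 10, 11, 12, 13, 14, from 2,2-dimethoxyacetaldehyde); 9 steps from (S)-lactic acid.

Steps most likely to fail:

Step 13 (bears the label "Proposed new method:"). The allenyl ketone may be consumed by intermolecular Michael addition or by oxygen-centred cycloisomerisation before the tethered enol ether engages, or the push–pull alkene may be too weak a 2π partner, so that the ring closure stalls. The fallback builds the rings stepwise by known polar reactions; it sets out from 25 and comes back at 28. Mild aqueous acid (oxalic acid, THF/H2O, 0 °C) would hydrolyse the enol ether of 25 to the β-keto aldehyde tert-butyl (2E,9R)-9-{[2,4-bis(methoxymethoxy)-6-methylbenzoyl]oxy}-9-methyl-4,8,10,12-tetraoxododec-2-en-6-ynoate F1. Its 1,3-dicarbonyl carbon C8a is a much stronger carbon nucleophile and should add in an intramolecular Michael reaction (Cs2CO3 cat., MeCN, 0 °C) to the ynone β-carbon C4a, closing ring A as the formyl cyclohexenedione tert-butyl (2E)-5-[(4S)-4-{[2,4-bis(methoxymethoxy)-6-methylbenzoyl]oxy}-6-formyl-4-methyl-3,5-dioxocyclohex-1-en-1-yl]-4-oxopent-2-enoate F2. Acid-catalysed cyclodehydration of the 1,5-dicarbonyl unit C1/C3 of F2 (pyridinium p-toluenesulfonate, toluene, 4 Å sieves) would then close ring B and give 28.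

Step 10. Acyl transfer to the congested tertiary alkoxide may be slower than migration of the neighbouring silyl group onto the alkoxide oxygen or than decay of the acyl fluoride. The fallback replaces acylation by an acyl halide with ring-opening of a benzodioxinone; it sets out from 9 and 20 and comes back at 23. Orsellinic acid 9 would be condensed with acetone (CF3CO2H, (CF3CO)2O) to 7-hydroxy-2,2,5-trimethyl-4H-1,3-benzodioxin-4-one F3 and capped (MeOCH2Cl, i-Pr2NEt) to 7-(methoxymethoxy)-2,2,5-trimethyl-4H-1,3-benzodioxin-4-one F4. The lithium alkoxide 22 should open the lactone carbonyl of F4, which is held coplanar with the ring and carries only one flanking substituent, with loss of acetone, to give the salicylate tert-butyl (2E,9S,11E)-12-ethoxy-9-{[2-hydroxy-4-(methoxymethoxy)-6-methylbenzoyl]oxy}-9-methyl-10-oxo-4,8-bis[(triethylsilyl)oxy]dodeca-2,11-dien-6-ynoate F5. Alkylation of its phenol (MeOCH2Cl, i-Pr2NEt, NaI, 40 °C) gives 23.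

Step 8. The acetylide may attack the ethoxy enone (1,2-addition at C8 or addition–elimination at C1) in competition with the lactone carbonyl. The fallback masks C8 as a Weinreb amide until the alkyne is in place; it sets out from 13 and comes back at 23.
- The enolate 15 would be carbamoylated with N-methoxy-N-methylcarbamoyl chloride, again anti to the tert-butyl group, to (2S,4R)-2-tert-butyl-N-methoxy-N,4-dimethyl-5-oxo-1,3-dioxolane-4-carboxamide F6.
- Acetylide 17 then finds the lactone as the only carbonyl reactive at −78 °C and gives, after protonation, the hydroxy ynone tert-butyl (2E,9S)-9-hydroxy-10-[methoxy(methyl)amino]-9-methyl-8,10-dioxo-4-[(triethylsilyl)oxy]dec-2-en-6-ynoate F7.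
- Luche reduction as in step 8 gives the diol tert-butyl (2E,9S)-8,9-dihydroxy-10-[methoxy(methyl)amino]-9-methyl-10-oxo-4-[(triethylsilyl)oxy]dec-2-en-6-ynoate F8.
- Silylation as in step 9 gives tert-butyl (2E,9S)-9-hydroxy-10-[methoxy(methyl)amino]-9-methyl-10-oxo-4,8-bis[(triethylsilyl)oxy]dec-2-en-6-ynoate F9.
- Its lithium alkoxide F10 is aroylated with 21 as in step 10 to tert-butyl (2E,9S)-9-{[2,4-bis(methoxymethoxy)-6-methylbenzoyl]oxy}-10-[methoxy(methyl)amino]-9-methyl-10-oxo-4,8-bis[(triethylsilyl)oxy]dec-2-en-6-ynoate F11.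
- Ethynylmagnesium bromide (THF, −78 → 0 °C) would convert the amide into the terminal ynone tert-butyl (2E,9S)-9-{[2,4-bis(methoxymethoxy)-6-methylbenzoyl]oxy}-9-methyl-10-oxo-4,8-bis[(triethylsilyl)oxy]dodec-2-ene-6,11-diynoate F12.
- DABCO-catalysed conjugate addition of ethanol to F12 installs the (E)-ethoxy enone, which is 23.

**Further compounds**

F1 | step 13 | tert-butyl (2E,9R)-9-{[2,4-bis(methoxymethoxy)-6-methylbenzoyl]oxy}-9-methyl-4,8,10,12-tetraoxododec-2-en-6-ynoate | Cc1cc(OCOC)cc(OCOC)c1C(=O)O[C@@](C(=O)CC=O)(C)C(=O)C#CCC(=O)/C=C/C(=O)OC(C)(C)C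
F2 | step 13 | tert-butyl (2E)-5-[(4S)-4-{[2,4-bis(methoxymethoxy)-6-methylbenzoyl]oxy}-6-formyl-4-methyl-3,5-dioxocyclohex-1-en-1-yl]-4-oxopent-2-enoate | Cc1cc(OCOC)cc(OCOC)c1C(=O)O[C@@]1(C)C(=O)C=C(CC(=O)/C=C/C(=O)OC(C)(C)C)C(C=O)C1=O
F3 | step 10 | 7-hydroxy-2,2,5-trimethyl-4H-1,3-benzodioxin-4-one | Cc1cc(O)cc2OC(C)(C)OC(=O)c12
F4 | step 10 | 7-(methoxymethoxy)-2,2,5-trimethyl-4H-1,3-benzodioxin-4-one | Cc1cc(OCOC)cc2OC(C)(C)OC(=O)c12
F5 | step 10 | tert-butyl (2E,9S,11E)-12-ethoxy-9-{[2-hydroxy-4-(methoxymethoxy)-6-methylbenzoyl]oxy}-9-methyl-10-oxo-4,8-bis[(triethylsilyl)oxy]dodeca-2,11-dien-6-ynoate | Cc1cc(OCOC)cc(O)c1C(=O)O[C@@](C(=O)/C=C/OCC)(C)C(O[Si](CC)(CC)CC)C#CCC(O[Si](CC)(CC)CC)/C=C/C(=O)OC(C)(C)C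
F6 | step 8 | (2S,4R)-2-tert-butyl-N-methoxy-N,4-dimethyl-5-oxo-1,3-dioxolane-4-carboxamide | C[C@]1(C(=O)N(C)OC)O[C@H](C(C)(C)C)OC1=O
F7 | step 8 | tert-butyl (2E,9S)-9-hydroxy-10-[methoxy(methyl)amino]-9-methyl-8,10-dioxo-4-[(triethylsilyl)oxy]dec-2-en-6-ynoate | CON(C)C(=O)[C@@](C)(O)C(=O)C#CCC(O[Si](CC)(CC)CC)/C=C/C(=O)OC(C)(C)C
F8 | step 8 | tert-butyl (2E,9S)-8,9-dihydroxy-10-[methoxy(methyl)amino]-9-methyl-10-oxo-4-[(triethylsilyl)oxy]dec-2-en-6-ynoate | CON(C)C(=O)[C@@](C)(O)C(O)C#CCC(O[Si](CC)(CC)CC)/C=C/C(=O)OC(C)(C)C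
F9 | step 8 | tert-butyl (2E,9S)-9-hydroxy-10-[methoxy(methyl)amino]-9-methyl-10-oxo-4,8-bis[(triethylsilyl)oxy]dec-2-en-6-ynoate | CON(C)C(=O)[C@@](C)(O)C(O[Si](CC)(CC)CC)C#CCC(O[Si](CC)(CC)CC)/C=C/C(=O)OC(C)(C)C
F10 | step 8 | lithium alkoxide of F9 | [Li+].CON(C)C(=O)[C@@](C)([O-])C(O[Si](CC)(CC)CC)C#CCC(O[Si](CC)(CC)CC)/C=C/C(=O)OC(C)(C)C
F11 | step 8 | tert-butyl (2E,9S)-9-{[2,4-bis(methoxymethoxy)-6-methylbenzoyl]oxy}-10-[methoxy(methyl)amino]-9-methyl-10-oxo-4,8-bis[(triethylsilyl)oxy]dec-2-en-6-ynoate | Cc1cc(OCOC)cc(OCOC)c1C(=O)O[C@@](C(=O)N(C)OC)(C)C(O[Si](CC)(CC)CC)C#CCC(O[Si](CC)(CC)CC)/C=C/C(=O)OC(C)(C)C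
F12 | step 8 | tert-butyl (2E,9S)-9-{[2,4-bis(methoxymethoxy)-6-methylbenzoyl]oxy}-9-methyl-10-oxo-4,8-bis[(triethylsilyl)oxy]dodec-2-ene-6,11-diynoate | Cc1cc(OCOC)cc(OCOC)c1C(=O)O[C@@](C(=O)C#C)(C)C(O[Si](CC)(CC)CC)C#CCC(O[Si](CC)(CC)CC)/C=C/C(=O)OC(C)(C)C
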